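Ring A of this neo-clerodane (C1–C5 and C10, clerodane numbering) is cut into an unfunctionalised three-carbon bridge, C1–C2–C3, and a ring B enone bearing an acetyl group (C4 with C18) on quaternary C5. The key step exploits the 1,3-relationship, across C5, between C10 (β-carbon of the C8 enone) and the C4 ketone: allylidenetriphenylphosphorane adds through its γ-carbon to C10 and the ylide then closes onto C4, so one operation makes C1–C10 and C3=C4 and sets C10. The precursor, (R)-4-acetyl-2,4-dimethylcyclohex-2-enone, comes from a catalytic asymmetric Diels–Alder reaction; the side chain is attached later by B-alkyl Suzuki coupling.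

Key step: step 6

Assumption: clerodane numbering is used (ring A C1–C5/C10, ring B C5–C10, side chain C11–C16, methyl groups C17–C20); the (R)-configured oxazaborolidinium catalyst of step 2 is taken to give the (R)-aldehyde 4, and its enantiomer would be used if the opposite sense of induction operated.

Step 1
Reactants: 1 3-methylbut-3-en-2-one
Product: 2 2-methyl-3-(triisopropylsilyloxy)buta-1,3-diene
Conditions: TIPSOTf, Et3N, Et2O, 0 °C → rt
Reagents that add atoms: triisopropylsilyl trifluoromethanesulfonate, CC(C)[Si](OS(=O)(=O)C(F)(F)F)(C(C)C)C(C)C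
Why: Silyl enol ether formation: the ketone can enolise only towards its methyl group, so soft enolisation should give the 2-silyloxy diene directly.

Step 2
Reactants: 2 2-methyl-3-(triisopropylsilyloxy)buta-1,3-diene; 3 methacrolein (2-methylprop-2-enal)
Product: 4 (R)-1,3-dimethyl-4-(triisopropylsilyloxy)cyclohex-3-ene-1-carbaldehyde
Conditions: (R)-3,3-diphenyl-1-(2-methylphenyl)tetrahydro-1H,3H-pyrrolo[1,2-c][1,3,2]oxazaborole (20 mol%), Tf2NH (20 mol%), CH2Cl2, −78 → −40 °C
Reagents that add atoms: none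
Why: Catalytic asymmetric Diels–Alder reaction of a 2-substituted acrolein under oxazaborolidinium activation: the silyloxy group dictates the 1,4 ("para") orientation of the siloxy and formyl-bearing carbons, and the catalyst shields one face of the coordinated s-trans enal, which creates the quaternary C5 stereocentre (R).

Step 3
Reactants: 4 (R)-1,3-dimethyl-4-(triisopropylsilyloxy)cyclohex-3-ene-1-carbaldehyde
Product: 5 1-[(1R)-1,3-dimethyl-4-(triisopropylsilyloxy)cyclohex-3-en-1-yl]ethan-1-ol (carbinol epimers)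
Conditions: MeMgBr, THF, −78 → 0 °C; aq. NH4Cl
Reagents that add atoms: methylmagnesium bromide, C[Mg]Br
Why: Grignard addition to the aldehyde (the silyl enol ether is inert); the carbinol centre is formed without control and is removed in step 4.

Step 4
Reactants: 5 1-[(1R)-1,3-dimethyl-4-(triisopropylsilyloxy)cyclohex-3-en-1-yl]ethan-1-ol
Product: 6 1-[(1R)-1,3-dimethyl-4-(triisopropylsilyloxy)cyclohex-3-en-1-yl]ethan-1-one
Conditions: Dess–Martin periodinane, CH2Cl2, 0 °C → rt
Reagents that add atoms: none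
Why: Dess–Martin oxidation of the secondary alcohol should give the methyl ketone (C4 with C18) without touching the silyl enol ether or the quaternary centre.

Step 5
Reactants: 6 1-[(1R)-1,3-dimethyl-4-(triisopropylsilyloxy)cyclohex-3-en-1-yl]ethan-1-one
Product: 7 (R)-4-acetyl-2,4-dimethylcyclohex-2-en-1-one
Conditions: Pd(OAc)2 (1.1 equiv), MeCN, 40 °C
Reagents that add atoms: none
Why: Ito–Saegusa oxidation: the divalent palladium enolate formed from the silyl enol ether undergoes β-hydride elimination towards the ring CH2 (C10) and so unveils the C8 enone with C10 as its β-carbon.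

Step 6
Reactants: 7 (R)-4-acetyl-2,4-dimethylcyclohex-2-en-1-one
Product: 10 (4aR,8aR)-1,4a,5-trimethyl-3,4,4a,8a-tetrahydronaphthalen-2(1H)-one (C1 epimers), via vinylphosphonium enolate 8 (not isolated), via allylic ylide ketone 9 (not isolated)
Conditions: CH2=CHCH2PPh3Br, KOt-Bu, THF, 0 °C; then 7, −78 → 65 °C
Reagents that add atoms: allyltriphenylphosphonium bromide, C=CC[P+](c1ccccc1)(c1ccccc1)c1ccccc1.[Br-]
Why: The ylide adds through its γ-carbon to C10 of the enone (conjugate addition), the resulting enolate 8 passes a proton from C1 to C9 to give allylic ylide 9, and its α-carbon (C3) then olefinates the C4 acetyl carbonyl with loss of Ph3PO. The closest known reaction type is the Büchi–Wüest cyclohexadiene annulation of allylidenetriphenylphosphorane with enones (tandem Michael addition/intramolecular Wittig reaction). Ring A is closed by the intramolecular Wittig step, a six-membered closure in which C3 attacks the C4 carbonyl; closure onto the C8 carbonyl would require a bridgehead alkene and is excluded. The new C10 stereocentre is controlled by quaternary C5: axial attack on the half-chair enone anti to the pseudoaxial, electron-withdrawing acetyl group should place C1 trans to C4 and hence give the trans ring fusion, whereas C9 is formed as an inconsequential epimer mixture. The step needs conjugate addition to outrun direct olefination, which the hindered carbonyl groups (α-quaternary acetyl, α-branched enone) and the soft, delocalised ylide should secure.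

Step 7
Reactants: 10 (4aR,8aR)-1,4a,5-trimethyl-3,4,4a,8a-tetrahydronaphthalen-2(1H)-one
Product: 11 (4aR,8aR)-1,4a,5-trimethyl-3,4,4a,7,8,8a-hexahydronaphthalen-2(1H)-one (C1 epimers)
Conditions: KO2CN=NCO2K, AcOH, MeOH, 0 °C → rt
Reagents that add atoms: none
Why: Diimide reduction: concerted syn transfer of H2 should occur at the cis-disubstituted C1=C2 bond of the diene much faster than at the hindered trisubstituted C3=C4 bond, and the ketone is inert.

Step 8
Reactants: 11 (4aR,8aR)-1,4a,5-trimethyl-3,4,4a,7,8,8a-hexahydronaphthalen-2(1H)-one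
Product: 13 tert-butyl 2-[(1R,4aR,8aS)-1,4a,5-trimethyl-2-oxo-1,2,3,4,4a,7,8,8a-octahydronaphthalen-1-yl]acetate, via potassium enolate 12 (not isolated)
Conditions: KH (0.97 equiv), THF, rt; then BrCH2CO2t-Bu, −78 → 0 °C
Reagents that add atoms: tert-butyl bromoacetate, CC(C)(C)OC(=O)CBr
Why: Enolate alkylation: equilibration with a slight deficit of KH should give the more substituted C8–C9 enolate, and the bromoacetate approaches anti to the axial C5 methyl group, which sets quaternary C9 with its methyl group cis to the C5 methyl group.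

Step 9
Reactants: 13 tert-butyl 2-[(1R,4aR,8aS)-1,4a,5-trimethyl-2-oxo-1,2,3,4,4a,7,8,8a-octahydronaphthalen-1-yl]acetate
Product: 14 tert-butyl 2-[(1R,4aR,8aR)-1,4a,5-trimethyl-2-methylidene-1,2,3,4,4a,7,8,8a-octahydronaphthalen-1-yl]acetate
Conditions: Ph3PCH3Br, KOt-Bu, toluene, 90 °C
Reagents that add atoms: methyltriphenylphosphonium bromide, C[P+](c1ccccc1)(c1ccccc1)c1ccccc1.[Br-]
Why: Wittig methylenation with methylenetriphenylphosphorane at elevated temperature should convert the hindered C8 ketone into the exocyclic alkene and leave the tert-butyl ester intact.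

Step 10
Reactants: 14 tert-butyl 2-[(1R,4aR,8aR)-1,4a,5-trimethyl-2-methylidene-1,2,3,4,4a,7,8,8a-octahydronaphthalen-1-yl]acetate
Product: 15 tert-butyl 2-[(1S,2R,4aR,8aR)-1,2,4a,5-tetramethyl-1,2,3,4,4a,7,8,8a-octahydronaphthalen-1-yl]acetate
Conditions: H2 (20 bar), RhCl(PPh3)3 (10 mol%), benzene/EtOH, 40 °C
Reagents that add atoms: none
Why: Homogeneous hydrogenation with RhCl(PPh3)3 reduces the 1,1-disubstituted alkene but not the trisubstituted C3=C4 bond, and hydrogen should be delivered from the face opposite the axial C9 methyl group, which sets C8 with its methyl group equatorial and cis to the C9 methyl group.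

Step 11
Reactants: 15 tert-butyl 2-[(1S,2R,4aR,8aR)-1,2,4a,5-tetramethyl-1,2,3,4,4a,7,8,8a-octahydronaphthalen-1-yl]acetate
Product: 16 2-[(1S,2R,4aR,8aR)-1,2,4a,5-tetramethyl-1,2,3,4,4a,7,8,8a-octahydronaphthalen-1-yl]ethan-1-ol
Conditions: LiAlH4, THF, 0 °C → rt
Reagents that add atoms: none
Why: Hydride reduction of the ester to the primary alcohol (C12).

Step 12
Reactants: 16 2-[(1S,2R,4aR,8aR)-1,2,4a,5-tetramethyl-1,2,3,4,4a,7,8,8a-octahydronaphthalen-1-yl]ethan-1-ol
Product: 17 (1S,2R,4aR,8aR)-1-(2-iodoethyl)-1,2,4a,5-tetramethyl-1,2,3,4,4a,7,8,8a-octahydronaphthalene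
Conditions: I2, PPh3, imidazole, CH2Cl2, 0 °C → rt
Reagents that add atoms: iodine, II
Why: Appel-type iodination (SN2 displacement of the alkoxyphosphonium group at the primary carbon).

Step 13
Reactants: 18 but-2-yne-1,4-diol
Product: 20 4-[(tert-butyldimethylsilyl)oxy]but-2-yn-1-ol, via monosodium alkoxide 19 (not isolated)
Conditions: NaH (1 equiv), THF, 0 °C; TBSCl, rt
Reagents that add atoms: tert-butyldimethylsilyl chloride, CC(C)(C)[Si](C)(C)Cl
Why: Monosilylation through the sparingly soluble monosodium alkoxide differentiates the two hydroxyl groups of the symmetrical diol.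

Step 14
Reactants: 20 4-[(tert-butyldimethylsilyl)oxy]but-2-yn-1-ol
Product: 22 (Z)-4-[(tert-butyldimethylsilyl)oxy]-3-iodobut-2-en-1-ol, via cyclic vinylalanate 21 (not isolated)
Conditions: NaAlH2(OCH2CH2OCH3)2, THF, 0 °C → rt; then I2, −78 °C
Reagents that add atoms: iodine, II
Why: Alkoxide-directed trans-hydroalumination places aluminium on the alkyne carbon remote from the free hydroxyl group and iodinolysis occurs with retention, so the (Z)-iodoalkene should form with iodine cis to the CH2OH group.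

Step 15
Reactants: 17 (1S,2R,4aR,8aR)-1-(2-iodoethyl)-1,2,4a,5-tetramethyl-1,2,3,4,4a,7,8,8a-octahydronaphthalene; 22 (Z)-4-[(tert-butyldimethylsilyl)oxy]-3-iodobut-2-en-1-ol
Product: 25 (2E)-3-{[(tert-butyldimethylsilyl)oxy]methyl}-5-[(1S,2R,4aR,8aR)-1,2,4a,5-tetramethyl-1,2,3,4,4a,7,8,8a-octahydronaphthalen-1-yl]pent-2-en-1-ol, via alkyllithium 23 (not isolated), via lithium alkyl(methoxy)borate 24 (not isolated)
Conditions: t-BuLi (2.1 equiv), Et2O, −78 °C; B-methoxy-9-BBN, THF, −78 °C → rt; then 22, PdCl2[1,1'-bis(diphenylphosphino)ferrocene] (5 mol%), AsPh3, K3PO4 (aq.), DMF, rt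
Reagents that add atoms: none
Why: Lithium–iodine exchange, transfer to boron and B-alkyl Suzuki–Miyaura coupling join C12 to C13 with retention of the alkene geometry, which should give the (E)-trisubstituted alkene with C12 cis to C15.

Step 16
Reactants: 25 (2E)-3-{[(tert-butyldimethylsilyl)oxy]methyl}-5-[(1S,2R,4aR,8aR)-1,2,4a,5-tetramethyl-1,2,3,4,4a,7,8,8a-octahydronaphthalen-1-yl]pent-2-en-1-ol
Product: 26 (2E)-3-{[(tert-butyldimethylsilyl)oxy]methyl}-5-[(1S,2R,4aR,8aR)-1,2,4a,5-tetramethyl-1,2,3,4,4a,7,8,8a-octahydronaphthalen-1-yl]pent-2-en-1-yl docosanoate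
Conditions: docosanoyl chloride, pyridine, DMAP (cat.), CH2Cl2, 0 °C → rt
Reagents that add atoms: docosanoyl chloride, CCCCCCCCCCCCCCCCCCCCCC(=O)Cl
Why: DMAP-catalysed acylation of the only free (primary allylic) hydroxyl group.

Step 17
Reactants: 26 (2E)-3-{[(tert-butyldimethylsilyl)oxy]methyl}-5-[(1S,2R,4aR,8aR)-1,2,4a,5-tetramethyl-1,2,3,4,4a,7,8,8a-octahydronaphthalen-1-yl]pent-2-en-1-yl docosanoate
Product: 27 (2E)-3-(hydroxymethyl)-5-[(1S,2R,4aR,8aR)-1,2,4a,5-tetramethyl-1,2,3,4,4a,7,8,8a-octahydronaphthalen-1-yl]pent-2-en-1-yl docosanoate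
Conditions: HF·pyridine, pyridine, THF, 0 °C → rt
Reagents that add atoms: none
Why: Fluoride cleaves the Si–O bond under buffered conditions that spare the allylic ester, and acyl migration is geometrically impossible because the two oxygenated carbons are trans across the alkene.

Compound list
1 | 3-methylbut-3-en-2-one | CC(=O)C(C)=C | starting material
2 | 2-methyl-3-(triisopropylsilyloxy)buta-1,3-diene | C=C(C)C(=C)O[Si](C(C)C)(C(C)C)C(C)C | intermediate
3 | methacrolein (2-methylprop-2-enal) | CC(=C)C=O | starting material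
4 | (R)-1,3-dimethyl-4-(triisopropylsilyloxy)cyclohex-3-ene-1-carbaldehyde | O=C[C@]1(C)CCC(O[Si](C(C)C)(C(C)C)C(C)C)=C(C)C1 | intermediate
5 | 1-[(1R)-1,3-dimethyl-4-(triisopropylsilyloxy)cyclohex-3-en-1-yl]ethan-1-ol (carbinol epimers) | CC(O)[C@]1(C)CCC(O[Si](C(C)C)(C(C)C)C(C)C)=C(C)C1 | intermediate
6 | 1-[(1R)-1,3-dimethyl-4-(triisopropylsilyloxy)cyclohex-3-en-1-yl]ethan-1-one | CC(=O)[C@]1(C)CCC(O[Si](C(C)C)(C(C)C)C(C)C)=C(C)C1 | intermediate
7 | (R)-4-acetyl-2,4-dimethylcyclohex-2-en-1-one | CC(=O)[C@]1(C)CCC(=O)C(C)=C1 | intermediate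
8 | vinylphosphonium enolate (conjugate adduct, C1 trans to the acetyl group; formed in the flask) | CC(=O)[C@]1(C)CCC([O-])=C(C)[C@H]1C/C=C/[P+](c1ccccc1)(c1ccccc1)c1ccccc1 | intermediate
9 | allylic ylide ketone (after proton transfer from C1 to C9; formed in the flask) | CC(=O)[C@]1(C)CCC(=O)C(C)[C@H]1/C=C\C=P(c1ccccc1)(c1ccccc1)c1ccccc1 | intermediate
10 | (4aR,8aR)-1,4a,5-trimethyl-3,4,4a,8a-tetrahydronaphthalen-2(1H)-one (trans-fused, C1 epimers) | CC1C(=O)CC[C@@]2(C)C(C)=CC=C[C@H]12 | intermediate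
11 | (4aR,8aR)-1,4a,5-trimethyl-3,4,4a,7,8,8a-hexahydronaphthalen-2(1H)-one (trans-fused, C1 epimers) | CC1C(=O)CC[C@@]2(C)C(C)=CCC[C@H]12 | intermediate
12 | potassium enolate of 11 (C8–C9 enolate; formed in the flask) | [K+].CC1=C([O-])CC[C@@]2(C)C(C)=CCC[C@H]12 | intermediate
13 | tert-butyl 2-[(1R,4aR,8aS)-1,4a,5-trimethyl-2-oxo-1,2,3,4,4a,7,8,8a-octahydronaphthalen-1-yl]acetate | CC(C)(C)OC(=O)C[C@@]1(C)C(=O)CC[C@@]2(C)C(C)=CCC[C@H]12 | intermediate
14 | tert-butyl 2-[(1R,4aR,8aR)-1,4a,5-trimethyl-2-methylidene-1,2,3,4,4a,7,8,8a-octahydronaphthalen-1-yl]acetate | CC(C)(C)OC(=O)C[C@@]1(C)C(=C)CC[C@@]2(C)C(C)=CCC[C@H]12 | intermediate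
15 | tert-butyl 2-[(1S,2R,4aR,8aR)-1,2,4a,5-tetramethyl-1,2,3,4,4a,7,8,8a-octahydronaphthalen-1-yl]acetate | CC(C)(C)OC(=O)C[C@@]1(C)[C@H](C)CC[C@@]2(C)C(C)=CCC[C@H]12 | intermediate
16 | 2-[(1S,2R,4aR,8aR)-1,2,4a,5-tetramethyl-1,2,3,4,4a,7,8,8a-octahydronaphthalen-1-yl]ethan-1-ol | OCC[C@@]1(C)[C@H](C)CC[C@@]2(C)C(C)=CCC[C@H]12 | intermediate
17 | (1S,2R,4aR,8aR)-1-(2-iodoethyl)-1,2,4a,5-tetramethyl-1,2,3,4,4a,7,8,8a-octahydronaphthalene | ICC[C@@]1(C)[C@H](C)CC[C@@]2(C)C(C)=CCC[C@H]12 | intermediate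
18 | but-2-yne-1,4-diol | OCC#CCO | starting material
19 | monosodium alkoxide of but-2-yne-1,4-diol (formed in the flask) | [Na+].[O-]CC#CCO | intermediate
20 | 4-[(tert-butyldimethylsilyl)oxy]but-2-yn-1-ol | OCC#CCO[Si](C)(C)C(C)(C)C | intermediate
21 | cyclic sodium vinylalanate (aluminium on the carbon bearing CH2OTBS, cis to the CH2O–Al arm; formed in the flask) | [Na+].COCCO[Al-]1(OCCOC)OCC=C1CO[Si](C)(C)C(C)(C)C | intermediate
22 | (Z)-4-[(tert-butyldimethylsilyl)oxy]-3-iodobut-2-en-1-ol | OC/C=C(/CO[Si](C)(C)C(C)(C)C)I | intermediate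
23 | alkyllithium from 17 (formed in the flask) | [Li]CC[C@@]1(C)[C@H](C)CC[C@@]2(C)C(C)=CCC[C@H]12 | intermediate
24 | lithium B-alkyl-B-methoxy-9-borabicyclo[3.3.1]nonane borate (formed in the flask) | [Li+].CO[B-]1(CC[C@@]2(C)[C@H](C)CC[C@@]3(C)C(C)=CCC[C@H]23)C2CCCC1CCC2 | intermediate
25 | (2E)-3-{[(tert-butyldimethylsilyl)oxy]methyl}-5-[(1S,2R,4aR,8aR)-1,2,4a,5-tetramethyl-1,2,3,4,4a,7,8,8a-octahydronaphthalen-1-yl]pent-2-en-1-ol | OC/C=C(/CO[Si](C)(C)C(C)(C)C)CC[C@@]1(C)[C@H](C)CC[C@@]2(C)C(C)=CCC[C@H]12 | intermediate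
26 | (2E)-3-{[(tert-butyldimethylsilyl)oxy]methyl}-5-[(1S,2R,4aR,8aR)-1,2,4a,5-tetramethyl-1,2,3,4,4a,7,8,8a-octahydronaphthalen-1-yl]pent-2-en-1-yl docosanoate | CCCCCCCCCCCCCCCCCCCCCC(=O)OC/C=C(/CO[Si](C)(C)C(C)(C)C)CC[C@@]1(C)[C@H](C)CC[C@@]2(C)C(C)=CCC[C@H]12 | intermediate
27 | (2E)-3-(hydroxymethyl)-5-[(1S,2R,4aR,8aR)-1,2,4a,5-tetramethyl-1,2,3,4,4a,7,8,8a-octahydronaphthalen-1-yl]pent-2-en-1-yl docosanoate (clerodane 5R,8R,9S,10R) | CCCCCCCCCCCCCCCCCCCCCC(=O)OC/C=C(/CO)CC[C@@]1(C)[C@H](C)CC[C@@]2(C)C(C)=CCC[C@H]12 | target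

Total step count: 17. Longest linear sequence: 15 steps (steps 1–12 and 15–17); steps 13–14 make the side-chain fragment.

Steps most likely to fail

1. Step 6. The ylide may olefinate a carbonyl group directly instead of adding in conjugate fashion, or the conjugate addition may occur on the face syn to the acetyl group and lead to a cis ring fusion. The fallback sets out from 7 and returns at 11, making the two bonds one after the other by known chemistry. Copper-catalysed conjugate addition of 3-butenylmagnesium bromide (CuBr·SMe2 cat., TMSCl, THF, −78 °C) should give the silyl enol ether 1-[(1R,2R)-2-(but-3-en-1-yl)-1,3-dimethyl-4-(trimethylsilyloxy)cyclohex-3-en-1-yl]ethan-1-one F1. Wittig methylenation of its acetyl group (Ph3P=CH2, THF) gives {[(3S,4R)-3-(but-3-en-1-yl)-2,4-dimethyl-4-(prop-1-en-2-yl)cyclohex-1-en-1-yl]oxy}trimethylsilane F2. Ring-closing metathesis with second-generation Grubbs catalyst (CH2Cl2, 40 °C) closes C3=C4 to give trimethyl{[(4aR,8aS)-1,4a,5-trimethyl-3,4,4a,7,8,8a-hexahydronaphthalen-2-yl]oxy}silane F3, and hydrolysis (HCl, THF/H2O) returns to 11.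

2. Step 8. Deprotonation may occur towards C7 through incomplete equilibration, the enolate may be alkylated more than once, and any cis-fused material carried from step 6 cannot be corrected here. The fallback sets out from 11 and returns at 13. Dehydrogenation with 2-iodoxybenzoic acid (DMSO, 70 °C) gives the enone (4aS)-1,4a,5-trimethyl-4,4a,7,8-tetrahydronaphthalen-2(3H)-one F4, in which C10 is planar again. Reductive alkylation (Li, NH3/THF, t-BuOH, −78 °C; NH3 removed; BrCH2CO2t-Bu) then fixes the trans ring fusion by axial protonation at C10 and alkylates the regiodefined C8–C9 enolate at C9, returning to 13.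

3. Step 10. Hydrogen uptake at the hindered alkene may be slow, the facial selectivity at C8 may be poor, or the C3=C4 bond may be reduced or shifted. The fallback sets out from 14 and returns at 16. Hydroboration with the bulky 9-BBN and oxidation (NaOH, H2O2) gives tert-butyl 2-[(1R,2R,4aR,8aR)-2-(hydroxymethyl)-1,4a,5-trimethyl-1,2,3,4,4a,7,8,8a-octahydronaphthalen-1-yl]acetate F5. Tosylation (TsCl, pyridine) gives tert-butyl 2-[(1R,2R,4aR,8aR)-1,4a,5-trimethyl-2-{[(4-methylbenzenesulfonyl)oxy]methyl}-1,2,3,4,4a,7,8,8a-octahydronaphthalen-1-yl]acetate F6. LiAlH4 then reduces the tosylate to the C8 methyl group and the ester to the alcohol in one operation, returning to 16.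

Further compounds
F1 | step 6 | 1-[(1R,2R)-2-(but-3-en-1-yl)-1,3-dimethyl-4-(trimethylsilyloxy)cyclohex-3-en-1-yl]ethan-1-one | CC(=O)[C@]1(C)CCC(O[Si](C)(C)C)=C(C)[C@H]1CCC=C
F2 | step 6 | {[(3S,4R)-3-(but-3-en-1-yl)-2,4-dimethyl-4-(prop-1-en-2-yl)cyclohex-1-en-1-yl]oxy}trimethylsilane | C=C(C)[C@]1(C)CCC(O[Si](C)(C)C)=C(C)[C@H]1CCC=C
F3 | step 6 | trimethyl{[(4aR,8aS)-1,4a,5-trimethyl-3,4,4a,7,8,8a-hexahydronaphthalen-2-yl]oxy}silane | CC1=C(O[Si](C)(C)C)CC[C@@]2(C)C(C)=CCC[C@H]12
F4 | step 8 | (4aS)-1,4a,5-trimethyl-4,4a,7,8-tetrahydronaphthalen-2(3H)-one | CC1=C2CCC=C(C)[C@]2(C)CCC1=O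
F5 | step 10 | tert-butyl 2-[(1R,2R,4aR,8aR)-2-(hydroxymethyl)-1,4a,5-trimethyl-1,2,3,4,4a,7,8,8a-octahydronaphthalen-1-yl]acetate | CC(C)(C)OC(=O)C[C@@]1(C)[C@H](CO)CC[C@@]2(C)C(C)=CCC[C@H]12
F6 | step 10 | tert-butyl 2-[(1R,2R,4aR,8aR)-1,4a,5-trimethyl-2-{[(4-methylbenzenesulfonyl)oxy]methyl}-1,2,3,4,4a,7,8,8a-octahydronaphthalen-1-yl]acetate | CC(C)(C)OC(=O)C[C@@]1(C)[C@H](COS(=O)(=O)c3ccc(C)cc3)CC[C@@]2(C)C(C)=CCC[C@H]12
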